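**Retrosynthetic overview**
- The target is two isoflavones joined C3'–C3''' through their B rings. The last disconnection opens ring C of the chlorine-free half (C4–C4a, C2–C3, O1–C2) to a biaryl acetic acid, phloroglucinol and one carbon from DMF.
- The strategy rests on ring A of the chlorine-free half (C4a, C5–C8, C8a, hydroxyls on C5 and C7). It maps onto phloroglucinol, whose three ring CH carbons and three hydroxyls are equivalent, so acylation and O1–C2 closure raise no regiochemical question.
- Ring A of the other half carries chlorine on C8 and is not symmetric. It is therefore built first, from a phenol whose single free hydroxyl sits next to the chlorine.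
- The biaryl bond comes from a Suzuki coupling of the chlorinated isoflavone boronate with the same bromo acid that supplied its ring B.
- Ring order: ring C of the chlorinated half (steps 1–2), biaryl bond (steps 3–4), demethylation (step 5), ring C of the chlorine-free half last (step 6).

Key step: step 6

Assumption: 2-chloro-3,5-dimethoxyphenol, the ring A building block of griseofulvin chemistry, is taken as a purchasable starting material.

**Step 1**
Reactants: 1 (3-bromo-4-methoxyphenyl)acetic acid; 2 2-chloro-3,5-dimethoxyphenol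
Product: 3 2-(3-bromo-4-methoxyphenyl)-1-(3-chloro-2-hydroxy-4,6-dimethoxyphenyl)ethan-1-one
Conditions: BF3·OEt2 (Lewis acid and solvent), 85 °C, Ar; aq. NaOAc work-up
Reagents that add atoms: none
Why: BF3-promoted Friedel–Crafts acylation of an electron-rich phenol by an arylacetic acid should go to C6 of 2, the only free carbon ortho to the hydroxyl (C2 is blocked by chlorine), where the ketone is held as a boron chelate, whereas C4 between the two methoxy groups is more hindered and offers no chelate.

**Step 2**
Reactants: 3 2-(3-bromo-4-methoxyphenyl)-1-(3-chloro-2-hydroxy-4,6-dimethoxyphenyl)ethan-1-one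
Product: 5 3-(3-bromo-4-methoxyphenyl)-8-chloro-5,7-dimethoxy-4H-chromen-4-one, via enaminone 4 (not isolated)
Conditions: Me2NCH(OMe)2 (3 equiv), toluene, 95 °C; then AcOH, 60 °C
Reagents that add atoms: N,N-dimethylformamide dimethyl acetal, COC(OC)N(C)C
Why: Condensation of the acetal at the doubly activated benzylic methylene gives enaminone 4, and addition of the only ortho hydroxyl with loss of dimethylamine closes the pyranone (the standard deoxybenzoin route to isoflavones), which places chlorine at C8 because that hydroxyl lies next to it.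

**Step 3**
Reactants: 5 3-(3-bromo-4-methoxyphenyl)-8-chloro-5,7-dimethoxy-4H-chromen-4-one
Product: 6 8-chloro-5,7-dimethoxy-3-[4-methoxy-3-(4,4,5,5-tetramethyl-1,3,2-dioxaborolan-2-yl)phenyl]-4H-chromen-4-one
Conditions: B2pin2, Pd(dppf)Cl2 (cat.), KOAc, 1,4-dioxane, 90 °C
Reagents that add atoms: bis(pinacolato)diboron, CC1(C)OB(OC1(C)C)B1OC(C)(C)C(C)(C)O1
Why: Miyaura borylation should take place only at the C–Br bond, since zerovalent palladium with dppf does not insert into the electron-rich C–Cl bond flanked by two oxygen-bearing carbons, and KOAc is too weak a base to open the pyranone.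

**Step 4**
Reactants: 6 8-chloro-5,7-dimethoxy-3-[4-methoxy-3-(4,4,5,5-tetramethyl-1,3,2-dioxaborolan-2-yl)phenyl]-4H-chromen-4-one; 1 (3-bromo-4-methoxyphenyl)acetic acid
Product: 7 [5'-(8-chloro-5,7-dimethoxy-4-oxo-4H-chromen-3-yl)-2',6-dimethoxybiphenyl-3-yl]acetic acid
Conditions: Pd(dppf)Cl2 (cat.), K3PO4 (4 equiv), 1,4-dioxane/H2O, 85 °C; then 1 M HCl
Reagents that add atoms: none
Why: Suzuki–Miyaura coupling, in which zerovalent palladium inserts into the C–Br bond of 1 (present as its carboxylate) and not into the C–Cl bond of 6, and the phosphate-activated boronate transmetalates to give the 2,2'-dimethoxybiaryl, which has no stable chiral axis.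

**Step 5**
Reactants: 7 [5'-(8-chloro-5,7-dimethoxy-4-oxo-4H-chromen-3-yl)-2',6-dimethoxybiphenyl-3-yl]acetic acid
Product: 8 [5'-(8-chloro-5,7-dihydroxy-4-oxo-4H-chromen-3-yl)-2',6-dihydroxybiphenyl-3-yl]acetic acid
Conditions: BBr3 (12 equiv), CH2Cl2, −78 → 40 °C; ice/H2O quench (no alcohol)
Reagents that add atoms: none
Why: Lewis-acid ether cleavage (boron binds the ether oxygen, bromide attacks the methyl group) should free all four phenols while the aryl chloride, the chromone and the acid survive, and the aqueous quench avoids esterification of the acid.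

**Step 6**
Reactants: 8 [5'-(8-chloro-5,7-dihydroxy-4-oxo-4H-chromen-3-yl)-2',6-dihydroxybiphenyl-3-yl]acetic acid; 9 phloroglucinol; 10 N,N-dimethylformamide (source of C2)
Product: 13 bisoflavolin N, via deoxybenzoin 11 (not isolated), via enaminone 12 (not isolated)
Conditions: 9 (3 equiv), BF3·OEt2 (Lewis acid and solvent), 80 °C, Ar; then DMF, MeSO2Cl (5 equiv), 75 °C; aq. NaOAc, then MeOH/H2O, 60 °C
Reagents that add atoms: none
Why: BF3 activates the carboxylic acid of 8, which C-acylates phloroglucinol (Friedel–Crafts acylation) to give deoxybenzoin 11 as a boron chelate between the ketone and one ortho hydroxyl; the iminium salt formed from DMF and MeSO2Cl then attacks the enolised benzylic carbon, and loss of methanesulfonate gives the iminium form of enaminone 12. The closest known reaction type is the one-pot BF3·OEt2/DMF/MeSO2Cl conversion of phenols and arylacetic acids into 5,7-dihydroxyisoflavones, which is run on unprotected polyphenols. Ring C of the chlorine-free half (O1, C2, C3, C4, C4a, C8a) closes by 6-exo-trig addition of the second ortho hydroxyl to the iminium carbon, and loss of dimethylamine gives the C2=C3 double bond. No stereocentre is formed. The step needs chemoselectivity between phloroglucinol and the phenolic rings of 8 itself: phloroglucinol is in excess and is by far the most nucleophilic arene present, while C6 of the chlorinated chromone is deactivated by the chelated C4 carbonyl and by chlorine, just as C6 and C8 of the finished chlorine-free half tolerate these conditions. No regiochemical control is needed on the new ring A, because the three ring CH carbons of phloroglucinol and the two hydroxyls flanking the new ketone are equivalent.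

**Compound list**
1 | (3-bromo-4-methoxyphenyl)acetic acid | COc1ccc(CC(=O)O)cc1Br | starting material
2 | 2-chloro-3,5-dimethoxyphenol | COc1cc(O)c(Cl)c(OC)c1 | starting material
3 | 2-(3-bromo-4-methoxyphenyl)-1-(3-chloro-2-hydroxy-4,6-dimethoxyphenyl)ethan-1-one | COc1ccc(CC(=O)c2c(O)c(Cl)c(OC)cc2OC)cc1Br | intermediate
4 | (E)-2-(3-bromo-4-methoxyphenyl)-1-(3-chloro-2-hydroxy-4,6-dimethoxyphenyl)-3-(dimethylamino)prop-2-en-1-one (enaminone, drawn as the E isomer; the geometry is lost on ring closure) | CN(C)/C=C(\c1ccc(OC)c(Br)c1)C(=O)c1c(O)c(Cl)c(OC)cc1OC | intermediate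
5 | 3-(3-bromo-4-methoxyphenyl)-8-chloro-5,7-dimethoxy-4H-chromen-4-one | COc1ccc(-c2coc3c(Cl)c(OC)cc(OC)c3c2=O)cc1Br | intermediate
6 | 8-chloro-5,7-dimethoxy-3-[4-methoxy-3-(4,4,5,5-tetramethyl-1,3,2-dioxaborolan-2-yl)phenyl]-4H-chromen-4-one | COc1ccc(-c2coc3c(Cl)c(OC)cc(OC)c3c2=O)cc1B1OC(C)(C)C(C)(C)O1 | intermediate
7 | [5'-(8-chloro-5,7-dimethoxy-4-oxo-4H-chromen-3-yl)-2',6-dimethoxybiphenyl-3-yl]acetic acid | COc1ccc(CC(=O)O)cc1-c1cc(-c2coc3c(Cl)c(OC)cc(OC)c3c2=O)ccc1OC | intermediate
8 | [5'-(8-chloro-5,7-dihydroxy-4-oxo-4H-chromen-3-yl)-2',6-dihydroxybiphenyl-3-yl]acetic acid | O=C(O)Cc1ccc(O)c(-c2cc(-c3coc4c(Cl)c(O)cc(O)c4c3=O)ccc2O)c1 | intermediate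
9 | phloroglucinol (benzene-1,3,5-triol) | Oc1cc(O)cc(O)c1 | starting material
10 | N,N-dimethylformamide | CN(C)C=O | starting material
11 | 2-[5'-(8-chloro-5,7-dihydroxy-4-oxo-4H-chromen-3-yl)-2',6-dihydroxybiphenyl-3-yl]-1-(2,4,6-trihydroxyphenyl)ethan-1-one (deoxybenzoin) | O=C(Cc1ccc(O)c(-c2cc(-c3coc4c(Cl)c(O)cc(O)c4c3=O)ccc2O)c1)c1c(O)cc(O)cc1O | intermediate
12 | (E)-2-[5'-(8-chloro-5,7-dihydroxy-4-oxo-4H-chromen-3-yl)-2',6-dihydroxybiphenyl-3-yl]-3-(dimethylamino)-1-(2,4,6-trihydroxyphenyl)prop-2-en-1-one (enaminone, drawn as the E isomer; the geometry is lost on ring closure) | CN(C)/C=C(\c1ccc(O)c(-c2cc(-c3coc4c(Cl)c(O)cc(O)c4c3=O)ccc2O)c1)C(=O)c1c(O)cc(O)cc1O | intermediate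
13 | bisoflavolin N | O=c1c(-c2ccc(O)c(-c3cc(-c4coc5c(Cl)c(O)cc(O)c5c4=O)ccc3O)c2)coc2cc(O)cc(O)c12 | target

**Step count and risks**
Total step count: 6. Longest linear sequence: 6 steps (1 and 2 → 3 → 5 → 6 → 7 → 8 → 13).

Steps most likely to fail:

1. Step 6. The activated acid may acylate phenolic rings of other molecules of 8 instead of phloroglucinol, or the boron-chelated polyphenol may stay undissolved in BF3·OEt2, so that oligomers form and ring C closes only in part. The fallback sets out from 7. The same one-pot acylation, formylation and closure with phloroglucinol 9 and DMF 10 (BF3·OEt2, 80 °C; then MeSO2Cl, 75 °C) is run on this tetramethyl ether acid, which is more soluble and has no free phenol to compete. It should give 8-chloro-3-[5'-(5,7-dihydroxy-4-oxo-4H-chromen-3-yl)-2',6-dimethoxybiphenyl-3-yl]-5,7-dimethoxy-4H-chromen-4-one F1. BBr3 in CH2Cl2 then removes the four methyl groups, and the route is rejoined at 13.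

2. Step 1. Acylation may go to C4 of the phenol (para to the hydroxyl, between the two methoxy groups), or stop at the O-acyl stage because chlorine lowers the reactivity of the ring. The fallback sets out from 1 and 2. The acid is first esterified on the phenol oxygen (DCC, DMAP, CH2Cl2) to give 2-chloro-3,5-dimethoxyphenyl (3-bromo-4-methoxyphenyl)acetate F2. A Fries rearrangement (TiCl4, 1,2-dichloroethane, 80 °C) then delivers the acyl group within the titanium phenoxide to the only free ortho carbon, and the route is rejoined at 3.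

3. Step 4. Protodeboronation of the ortho-methoxy boronate and hydroxide-induced opening of the pyranone may outrun transmetalation to the hindered partner in aqueous base. The fallback sets out from 1 and 5, reverses the roles of the partners and uses anhydrous conditions.
   - Acid 1 is converted (Boc2O, DMAP, t-BuOH) into tert-butyl (3-bromo-4-methoxyphenyl)acetate F3.
   - Miyaura borylation (B2pin2, Pd(dppf)Cl2, KOAc, 1,4-dioxane, 90 °C) gives tert-butyl [4-methoxy-3-(4,4,5,5-tetramethyl-1,3,2-dioxaborolan-2-yl)phenyl]acetate F4.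
   - Coupling of F4 with bromide 5 (Pd(dppf)Cl2, CsF, 1,4-dioxane, 90 °C, no water) gives tert-butyl [5'-(8-chloro-5,7-dimethoxy-4-oxo-4H-chromen-3-yl)-2',6-dimethoxybiphenyl-3-yl]acetate F5.
   - CF3CO2H in CH2Cl2 cleaves the tert-butyl ester, and the route is rejoined at 7.

**Further compounds**
F1 | step 6 | 8-chloro-3-[5'-(5,7-dihydroxy-4-oxo-4H-chromen-3-yl)-2',6-dimethoxybiphenyl-3-yl]-5,7-dimethoxy-4H-chromen-4-one | COc1ccc(-c2coc3cc(O)cc(O)c3c2=O)cc1-c1cc(-c2coc3c(Cl)c(OC)cc(OC)c3c2=O)ccc1OC
F2 | step 1 | 2-chloro-3,5-dimethoxyphenyl (3-bromo-4-methoxyphenyl)acetate | COc1ccc(CC(=O)Oc2cc(OC)cc(OC)c2Cl)cc1Br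
F3 | step 4 | tert-butyl (3-bromo-4-methoxyphenyl)acetate | COc1ccc(CC(=O)OC(C)(C)C)cc1Br
F4 | step 4 | tert-butyl [4-methoxy-3-(4,4,5,5-tetramethyl-1,3,2-dioxaborolan-2-yl)phenyl]acetate | COc1ccc(CC(=O)OC(C)(C)C)cc1B1OC(C)(C)C(C)(C)O1
F5 | step 4 | tert-butyl [5'-(8-chloro-5,7-dimethoxy-4-oxo-4H-chromen-3-yl)-2',6-dimethoxybiphenyl-3-yl]acetate | COc1ccc(CC(=O)OC(C)(C)C)cc1-c1cc(-c2coc3c(Cl)c(OC)cc(OC)c3c2=O)ccc1OC
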